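The central benzene ring is fully substituted: oxygen sits on C2, C4 and C6, and carbon groups sit on C1 (isobutyryl), C3 and C5 (the two CH(iPr)–syncarpyl arms). An ethoxy-substituted vinylketene and a 1-siloxyalkyne deliver exactly this O/C alternation regiospecifically.
The retrosynthesis cuts C1–C(=O)iPr first (Friedel–Crafts), then the ring bonds C3–C4, C4–C5 and C1–C2. This leads to a 3-ethoxycyclobutenone (future C4, C5, C6, C1, with one arm on its C4) and a silyl ynol ether (future C2, C3, with the other arm on its carbon terminus).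
Both partners come from one ester, made from syncarpic acid and (E)-4-methylpent-2-enal. The two syncarpyl rings are bought, and the arene is the only ring built; it closes in a single thermal cascade.
One iminium-catalysed Michael addition sets the arm centre, and the same batch feeds both partners, so both centres have the same sense (R,R). Residual minor enantiomer should end mainly in a separable (R,S) diastereomer.
The endgame is desilylation, C-acylation of the last ring CH, and one global O-dealkylation.

Key step: step 9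

Assumption: the 2-substituted syncarpyl ring is locally symmetric about its C2···C5 axis, so methylation of either enol oxygen gives the same enol ether; the target is written as one of its fast-exchanging enol tautomers.
Abbreviation used in names: MTD = 2-methoxy-3,3,5,5-tetramethyl-4,6-dioxocyclohex-1-en-1-yl, the O-methylated syncarpyl ring bonded through its C1.

Step 1
Reactants: 1 syncarpic acid; 2 (E)-4-methylpent-2-enal
Product: 3 (4S)-2-hydroxy-4-isopropyl-6,6,8,8-tetramethyl-3,4-dihydro-2H-chromene-5,7(6H,8H)-dione (lactol; both anomers)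
Conditions: (S)-2-{bis[3,5-bis(trifluoromethyl)phenyl](trimethylsilyloxy)methyl}pyrrolidine (10 mol %), CH2Cl2, 0 °C
Reagents that add atoms: none
Why: Iminium-catalysed asymmetric Michael addition of a cyclic 1,3-dicarbonyl compound to an enal, followed by spontaneous hemiacetal closure, is well established; in the s-trans (E)-iminium ion the CAr2(OSiMe3) group of the (S)-catalyst covers one face, so C2 of 1 should bond to Cβ of 2 from the open face and set the (S) centre, which is the only stereochemical event of the route.

Step 2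
Reactants: 3 lactol
Product: 4 (4S)-4-isopropyl-6,6,8,8-tetramethyl-3,4-dihydro-2H-chromene-2,5,7(6H,8H)-trione (enol δ-lactone)
Conditions: TEMPO (10 mol %), PhI(OAc)2 (1.3 equiv), CH2Cl2, rt
Reagents that add atoms: none
Why: Oxoammonium oxidation (TEMPO/PhI(OAc)2) of a lactol to its lactone is standard, runs close to neutrality and touches neither the stereocentre β to the new carbonyl group nor the tetrasubstituted, electron-poor ring double bond.

Step 3
Reactants: 4 enol δ-lactone
Product: 6 methyl (3S)-3-(MTD)-4-methylpentanoate, via enol ester 5 (not isolated)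
Conditions: MeOH, DMAP (5 mol %), rt; then TMSCHN2 (hexanes), PhMe–MeOH, 0 °C
Reagents that add atoms: methanol, CO; (trimethylsilyl)diazomethane, C[Si](C)(C)C=[N+]=[N-]
Why: The enol lactone is a vinylogous anhydride and should transfer its acyl group to methanol readily (nucleophilic acyl substitution), and the strongly acidic enol set free is then O-methylated by the diazoalkane in the way a carboxylic acid is esterified, which shuts off relactonisation and retro-Michael loss of the ring in all later steps.

Step 4
Reactants: 6 methyl ester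
Product: 7 (3S)-3-(MTD)-4-methylpentanoic acid
Conditions: LiOH, THF–H2O, 0 °C → rt; then 1 M HCl to pH 3
Reagents that add atoms: lithium hydroxide, [Li+].[OH-]
Why: Saponification should single out the unhindered CH2CO2Me group, because hydroxide addition to the vinylogous ester would have to occur at a fully substituted carbon next to a quaternary centre, and the stereocentre is β to the carboxylate and cannot epimerise.

Step 5
Reactants: 7 acid; 8 ethoxyacetylene
Product: 11 3-ethoxy-4-[(1R)-2-methyl-1-(MTD)propyl]cyclobut-2-en-1-one (mixture of C4 epimers), via acid chloride 9 (not isolated), via aldoketene 10 (not isolated)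
Conditions: Me2C=C(Cl)NMe2 (1.1 equiv), CH2Cl2, 0 °C; then added slowly to 8 (4 equiv), Et3N (1.5 equiv), Et2O, 0 °C → rt
Reagents that add atoms: none
Why: Neutral acid chloride formation with the α-chloroenamine, amine dehydrochlorination to the aldoketene and ketene–ynol ether [2+2] cycloaddition, in which the nucleophilic CH terminus of 8 attacks the ketene carbonyl carbon and the C(OEt) terminus closes onto the ketene α-carbon, is the established entry to 4-alkyl-3-ethoxycyclobutenones; ring carbon C4 forms as an epimer mixture that does not matter because it ends as an arene carbon.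

Step 6
Reactants: 6 methyl ester
Product: 12 (3S)-3-(MTD)-4-methylpentanal
Conditions: DIBAL-H (1.1 equiv), CH2Cl2, −78 °C; aq. Rochelle salt
Reagents that add atoms: none
Why: Partial ester reduction with DIBAL-H at −78 °C stops at the aluminium hemiacetal of the accessible side-chain ester, whereas both ring carbonyl groups are screened by adjacent quaternary or fully substituted carbons.

Step 7
Reactants: 12 aldehyde
Product: 14 (3R)-3-(MTD)-4-methylpent-1-yne, via enol nonaflate 13 (not isolated)
Conditions: n-C4F9SO2F (1.3 equiv), P2-Et phosphazene base (2.3 equiv), DMF, −20 °C → rt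
Reagents that add atoms: none
Why: One-pot nonaflation–elimination of an enolisable aldehyde is a known way to a terminal alkyne with the same carbon count: the enolate is O-sulfonylated, the alkenyl nonaflate loses nonaflate by E2 elimination, the ring ketones have no α-hydrogen and stay out of it, and a short reaction time at low temperature should keep the propargylic centre from isomerising.

Step 8
Reactants: 14 terminal alkyne
Product: 17 {[(3R)-3-(MTD)-4-methylpent-1-yn-1-yl]oxy}triisopropylsilane, via lithium acetylide 15 (not isolated), via lithium ynolate 16 (not isolated)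
Conditions: LDA (1.05 equiv), THF, −78 °C; t-BuOOLi (from anhydrous t-BuOOH + LiHMDS), −78 → 0 °C; TIPSOTf, −78 → 0 °C
Reagents that add atoms: tert-butyl hydroperoxide, CC(C)(C)OO; triisopropylsilyl triflate, CC(C)[Si](C(C)C)(C(C)C)OS(=O)(=O)C(F)(F)F
Why: Oxygenation of a lithium acetylide with lithium tert-butyl peroxide gives the lithium ynolate, which the bulky silyl triflate traps on oxygen, and since only amide bases are used the ring ketones never meet an alkyllithium while the charge on the acetylide and ynolate protects the neighbouring C–H from deprotonation.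

Step 9
Reactants: 11 cyclobutenone; 17 silyl ynol ether
Product: 22 3-ethoxy-2,6-bis[(1R)-2-methyl-1-(MTD)propyl]-5-(triisopropylsilyloxy)phenol, via vinylketene 18 (not isolated), via 4-alkenylcyclobutenone 19 (not isolated), via dienylketene 20 (not isolated), via cyclohexadienone 21 (not isolated)
Conditions: 17 (1.3 equiv), PhMe (0.5 M), Ar, sealed tube, 80 °C then 110 °C
Reagents that add atoms: none
Why: On heating, 11 undergoes conrotatory 4π cleavage of its C1–C4 bond with the arm turning outward, and the resulting vinylketene 18 is captured by 17 in a ketene–alkyne [2+2] that joins the arm-bearing alkyne carbon to the ketene carbonyl carbon and the silyloxy carbon to the ketene CH. Cyclobutenone 19 opens in a second 4π step to dienylketene 20, and the benzene ring closes by thermal disrotatory 6π electrocyclisation between the ketene carbon and the arm-bearing diene terminus, after which dienone 21 enolises to 22. This is the Danheiser benzannulation in its siloxyalkyne form, and 4-alkyl-3-alkoxycyclobutenones are known to give 2,6-dialkyl-3-silyloxy-5-alkoxyphenols in this way. No stereocentre is created: the ring centres of 11, 19 and 21 all end as sp2 carbons, and the two exocyclic centres are spectators that meet only neutral, aprotic heat. The selectivity required is regiochemical and is secured by the oxygen donor of 17, which makes the arm-bearing carbon the only nucleophilic terminus and so places both arms next to the new OH, the three oxygens 1,3,5 and one CH between OSi and OEt. High concentration and a slight excess of 17 should favour capture of 18 over its dimerisation, and the doubly flanked phenol of 22 is too hindered to be acylated by 18.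

Step 10
Reactants: 22 silyl ether
Product: 23 5-ethoxy-2,4-bis[(1R)-2-methyl-1-(MTD)propyl]benzene-1,3-diol
Conditions: TBAF–AcOH (1:1), THF, 0 °C
Reagents that add atoms: none
Why: Fluoride-induced desilylation cleaves the aryl silyl ether selectively, and the acetic acid buffer keeps the liberated phenol protonated so that it neither attacks the neighbouring vinylogous ester nor starts retro-Michael chemistry at the benzylic centres.

Step 11
Reactants: 23 resorcinol; 24 isobutyryl chloride
Product: 25 1-{2-ethoxy-4,6-dihydroxy-3,5-bis[(1R)-2-methyl-1-(MTD)propyl]phenyl}-2-methylpropan-1-one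
Conditions: 24 (2 equiv), TiCl4 (4 equiv), CH2Cl2, −20 → 0 °C; aq. work-up
Reagents that add atoms: none
Why: In this Friedel–Crafts acylation, directed by the titanium phenoxide, the ring carries three oxygen donors and a single unsubstituted carbon ortho to the freed OH, so the site is not in question and the high nucleophilicity of the ring should allow a temperature at which the arms are not disturbed.

Step 12
Reactants: 25 tris-ether
Product: 26 (R,R)-myrtucommulone A
Conditions: BBr3 (excess), CH2Cl2, −78 → 0 °C; then ice-water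
Reagents that add atoms: none
Why: In this boron tribromide ether cleavage the Lewis acid binds the aryl ketone/ortho-ethoxy chelate and the two vinylogous ester carbonyl groups, bromide then dealkylates by SN2 attack at the ethyl and methyl carbons, no bond at a stereocentre is involved, and the low temperature should avoid cyclodehydration of enol and phenol to a xanthene.

Compound list
1 | syncarpic acid | CC1(C)C(=O)CC(=O)C(C)(C)C1=O | starting material
2 | (E)-4-methylpent-2-enal | CC(C)/C=C/C=O | starting material
3 | (4S)-2-hydroxy-4-isopropyl-6,6,8,8-tetramethyl-3,4-dihydro-2H-chromene-5,7(6H,8H)-dione | OC1C[C@@H](C(C)C)C2=C(O1)C(C)(C)C(=O)C(C)(C)C2=O | intermediate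
4 | (4S)-4-isopropyl-6,6,8,8-tetramethyl-3,4-dihydro-2H-chromene-2,5,7(6H,8H)-trione | O=C1C[C@@H](C(C)C)C2=C(O1)C(C)(C)C(=O)C(C)(C)C2=O | intermediate
5 | methyl (3S)-3-(2-hydroxy-3,3,5,5-tetramethyl-4,6-dioxocyclohex-1-en-1-yl)-4-methylpentanoate | COC(=O)C[C@H](C1=C(O)C(C)(C)C(=O)C(C)(C)C1=O)C(C)C | intermediate
6 | methyl (3S)-3-(MTD)-4-methylpentanoate | COC(=O)C[C@H](C1=C(OC)C(C)(C)C(=O)C(C)(C)C1=O)C(C)C | intermediate
7 | (3S)-3-(MTD)-4-methylpentanoic acid | OC(=O)C[C@H](C1=C(OC)C(C)(C)C(=O)C(C)(C)C1=O)C(C)C | intermediate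
8 | ethoxyacetylene | CCOC#C | starting material
9 | (3S)-3-(MTD)-4-methylpentanoyl chloride | ClC(=O)C[C@H](C1=C(OC)C(C)(C)C(=O)C(C)(C)C1=O)C(C)C | intermediate
10 | (3R)-3-(MTD)-4-methylpent-1-en-1-one (aldoketene) | O=C=C[C@H](C1=C(OC)C(C)(C)C(=O)C(C)(C)C1=O)C(C)C | intermediate
11 | 3-ethoxy-4-[(1R)-2-methyl-1-(MTD)propyl]cyclobut-2-en-1-one (C4 epimers) | CCOC1=CC(=O)C1[C@H](C2=C(OC)C(C)(C)C(=O)C(C)(C)C2=O)C(C)C | intermediate
12 | (3S)-3-(MTD)-4-methylpentanal | O=CC[C@H](C1=C(OC)C(C)(C)C(=O)C(C)(C)C1=O)C(C)C | intermediate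
13 | (3R)-3-(MTD)-4-methylpent-1-en-1-yl nonafluorobutane-1-sulfonate (E/Z) | FC(F)(F)C(F)(F)C(F)(F)C(F)(F)S(=O)(=O)OC=C[C@H](C1=C(OC)C(C)(C)C(=O)C(C)(C)C1=O)C(C)C | intermediate
14 | (3R)-3-(MTD)-4-methylpent-1-yne | C#C[C@H](C1=C(OC)C(C)(C)C(=O)C(C)(C)C1=O)C(C)C | intermediate
15 | lithium acetylide of 14 | [Li]C#C[C@H](C1=C(OC)C(C)(C)C(=O)C(C)(C)C1=O)C(C)C | intermediate
16 | lithium (3R)-3-(MTD)-4-methylpent-1-yn-1-olate | [Li]OC#C[C@H](C1=C(OC)C(C)(C)C(=O)C(C)(C)C1=O)C(C)C | intermediate
17 | {[(3R)-3-(MTD)-4-methylpent-1-yn-1-yl]oxy}triisopropylsilane | CC(C)[Si](C(C)C)(C(C)C)OC#C[C@H](C1=C(OC)C(C)(C)C(=O)C(C)(C)C1=O)C(C)C | intermediate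
18 | (3Z,5R)-3-ethoxy-5-(MTD)-6-methylhepta-1,3-dien-1-one (vinylketene) | O=C=C/C(OCC)=C/[C@H](C1=C(OC)C(C)(C)C(=O)C(C)(C)C1=O)C(C)C | intermediate
19 | 4-[(Z)-1-ethoxy-3-(MTD)-4-methylpent-1-enyl]-2-[2-methyl-1-(MTD)propyl]-3-(triisopropylsilyloxy)cyclobut-2-en-1-one (arm centres unchanged; C4 unassigned) | O=C1C([C@H](C2=C(OC)C(C)(C)C(=O)C(C)(C)C2=O)C(C)C)=C(O[Si](C(C)C)(C(C)C)C(C)C)C1/C(OCC)=C/[C@H](C3=C(OC)C(C)(C)C(=O)C(C)(C)C3=O)C(C)C | intermediate
20 | 5-ethoxy-8-methyl-7-(MTD)-2-[2-methyl-1-(MTD)propyl]-3-(triisopropylsilyloxy)nona-1,3,5-trien-1-one (arm centres unchanged; C2 and C5 cis on C3=C4) | O=C=C([C@H](C2=C(OC)C(C)(C)C(=O)C(C)(C)C2=O)C(C)C)/C(O[Si](C(C)C)(C(C)C)C(C)C)=C\C(OCC)=C\[C@H](C3=C(OC)C(C)(C)C(=O)C(C)(C)C3=O)C(C)C | intermediate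
21 | 5-ethoxy-2,6-bis[2-methyl-1-(MTD)propyl]-3-(triisopropylsilyloxy)cyclohexa-2,4-dien-1-one (arm centres unchanged; C6 unassigned) | O=C1C([C@H](C2=C(OC)C(C)(C)C(=O)C(C)(C)C2=O)C(C)C)=C(O[Si](C(C)C)(C(C)C)C(C)C)C=C(OCC)C1[C@H](C3=C(OC)C(C)(C)C(=O)C(C)(C)C3=O)C(C)C | intermediate
22 | 3-ethoxy-2,6-bis[(1R)-2-methyl-1-(MTD)propyl]-5-(triisopropylsilyloxy)phenol | Oc1c([C@H](C2=C(OC)C(C)(C)C(=O)C(C)(C)C2=O)C(C)C)c(O[Si](C(C)C)(C(C)C)C(C)C)cc(OCC)c1[C@H](C3=C(OC)C(C)(C)C(=O)C(C)(C)C3=O)C(C)C | intermediate
23 | 5-ethoxy-2,4-bis[(1R)-2-methyl-1-(MTD)propyl]benzene-1,3-diol | Oc1c([C@H](C2=C(OC)C(C)(C)C(=O)C(C)(C)C2=O)C(C)C)c(O)cc(OCC)c1[C@H](C3=C(OC)C(C)(C)C(=O)C(C)(C)C3=O)C(C)C | intermediate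
24 | isobutyryl chloride | CC(C)C(Cl)=O | starting material
25 | 1-{2-ethoxy-4,6-dihydroxy-3,5-bis[(1R)-2-methyl-1-(MTD)propyl]phenyl}-2-methylpropan-1-one | CC(C)C(=O)c1c(O)c([C@H](C2=C(OC)C(C)(C)C(=O)C(C)(C)C2=O)C(C)C)c(O)c([C@H](C3=C(OC)C(C)(C)C(=O)C(C)(C)C3=O)C(C)C)c1OCC | intermediate
26 | (R,R)-myrtucommulone A | CC(C)C(=O)c1c(O)c([C@H](C2=C(O)C(C)(C)C(=O)C(C)(C)C2=O)C(C)C)c(O)c([C@H](C2=C(O)C(C)(C)C(=O)C(C)(C)C2=O)C(C)C)c1O | target

Total step count: 12.
Longest linear sequence: 10 steps (1, 2, 3, 6, 7, 8, 9, 10, 11, 12). The cyclobutenone branch (steps 4 and 5) leaves the main line at 6 and rejoins it in step 9.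

Steps most likely to fail

Step 9. Capture of the vinylketene by the α-branched ynol ether, and then the 6π closure, must bring two very large arms next to one ring carbon. If either event is too slow, the ketene is lost by dimerisation or re-closure and the ynol ether decays on long heating. The fallback carries only one arm through the annulation. It sets out from 17, which is heated with the parent 3-ethoxycyclobut-2-en-1-one F1 (from acetyl chloride, Et3N and 8) to give the mono-arm phenol F2. The operations of steps 10, 11 and 12 then lead through the resorcinol F3 and the aryl ketone F4 to (R)-semimyrtucommulone F5. The second arm is attached by base-mediated conjugate addition of the phloroglucinol anion of F5 (NaH, THF) to isobutylidenesyncarpic acid F6 (Knoevenagel condensation of 1 with isobutyraldehyde), a reaction type established for acylphloroglucinols and alkylidene 1,3-diones. The new centre forms without control, so the product has to be separated from the (R,S) diastereomer F7. The centre brought in with 17 ensures that the (R,R) isomer obtained is a single enantiomer. The fallback comes back to the route at 26.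

Step 5. The vinylogous ester oxygen may attack the acyl chloride or ketene carbon through a six-membered transition state, with loss of methyl chloride and relactonisation. The aldoketene may also dimerise ahead of the cycloaddition. The fallback makes the same vinylketene without a saturated acyl chloride and without the four-membered ring. It sets out from 7, which is activated with carbonyldiimidazole to the acyl imidazolide F8 and C-acylates magnesium ethyl malonate to give the β-keto ester F9. Triethyl orthoformate with catalytic acid gives the (E)-β-ethoxy enoate F10. Saponification gives the acid F11, and the α-chloroenamine gives the acid chloride F12, whose carbonyl group is conjugated and too remote for six-ring closure. Et3N in the presence of 17 effects 1,4-dehydrochlorination of F12 to 18 at or below room temperature. Gentle warming then completes the cascade through 19, 20 and 21, so the fallback comes back to the route at 22.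

Step 7. The strong base may isomerise the product through the propargyl–allenyl manifold, with erosion of configuration, or aldol self-condensation may outrun O-sulfonylation. The fallback avoids both the aldehyde and the terminal alkyne. It sets out from 6, whose ester enolate (LiHMDS, −78 °C) is brominated twice with BrCF2CF2Br, first to the α-bromo ester F13 and then to the α,α-dibromo ester F14. Double bromine–lithium exchange with t-BuLi (−78 → 0 °C) and loss of lithium methoxide give the ynolate, so the fallback comes back to the route at 16, which is silylated to 17 as in step 8. This path exposes the ring ketones to t-BuLi, which is why it is the second choice.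

Further compounds
F1 | step 9 | 3-ethoxycyclobut-2-en-1-one | CCOC1=CC(=O)C1
F2 | step 9 | 5-ethoxy-2-[(1R)-2-methyl-1-(MTD)propyl]-3-(triisopropylsilyloxy)phenol | Oc1cc(OCC)cc(O[Si](C(C)C)(C(C)C)C(C)C)c1[C@H](C2=C(OC)C(C)(C)C(=O)C(C)(C)C2=O)C(C)C
F3 | step 9 | 5-ethoxy-2-[(1R)-2-methyl-1-(MTD)propyl]benzene-1,3-diol | Oc1cc(OCC)cc(O)c1[C@H](C2=C(OC)C(C)(C)C(=O)C(C)(C)C2=O)C(C)C
F4 | step 9 | 1-{2-ethoxy-4,6-dihydroxy-5-[(1R)-2-methyl-1-(MTD)propyl]phenyl}-2-methylpropan-1-one | CC(C)C(=O)c1c(O)c([C@H](C2=C(OC)C(C)(C)C(=O)C(C)(C)C2=O)C(C)C)c(O)cc1OCC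
F5 | step 9 | (R)-semimyrtucommulone | CC(C)C(=O)c1c(O)c([C@H](C2=C(O)C(C)(C)C(=O)C(C)(C)C2=O)C(C)C)c(O)cc1O
F6 | step 9 | isobutylidenesyncarpic acid (2,2,4,4-tetramethyl-6-(2-methylpropylidene)cyclohexane-1,3,5-trione) | CC(C)C=C1C(=O)C(C)(C)C(=O)C(C)(C)C1=O
F7 | step 9 | (R,S)-myrtucommulone A (meso diastereomer) | CC(C)C(=O)c1c(O)c([C@H](C2=C(O)C(C)(C)C(=O)C(C)(C)C2=O)C(C)C)c(O)c([C@@H](C2=C(O)C(C)(C)C(=O)C(C)(C)C2=O)C(C)C)c1O
F8 | step 5 | (3S)-1-(imidazol-1-yl)-3-(MTD)-4-methylpentan-1-one | O=C(C[C@H](C1=C(OC)C(C)(C)C(=O)C(C)(C)C1=O)C(C)C)n1ccnc1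
F9 | step 5 | ethyl (5S)-5-(MTD)-6-methyl-3-oxoheptanoate | CCOC(=O)CC(=O)C[C@H](C1=C(OC)C(C)(C)C(=O)C(C)(C)C1=O)C(C)C
F10 | step 5 | ethyl (2E,5S)-3-ethoxy-5-(MTD)-6-methylhept-2-enoate | CCOC(=O)/C=C(/OCC)C[C@H](C1=C(OC)C(C)(C)C(=O)C(C)(C)C1=O)C(C)C
F11 | step 5 | (2E,5S)-3-ethoxy-5-(MTD)-6-methylhept-2-enoic acid | OC(=O)/C=C(/OCC)C[C@H](C1=C(OC)C(C)(C)C(=O)C(C)(C)C1=O)C(C)C
F12 | step 5 | (2E,5S)-3-ethoxy-5-(MTD)-6-methylhept-2-enoyl chloride | ClC(=O)/C=C(/OCC)C[C@H](C1=C(OC)C(C)(C)C(=O)C(C)(C)C1=O)C(C)C
F13 | step 7 | methyl (3S)-2-bromo-3-(MTD)-4-methylpentanoate (C2 epimers) | COC(=O)C(Br)[C@H](C1=C(OC)C(C)(C)C(=O)C(C)(C)C1=O)C(C)C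
F14 | step 7 | methyl (3S)-2,2-dibromo-3-(MTD)-4-methylpentanoate | COC(=O)C(Br)(Br)[C@H](C1=C(OC)C(C)(C)C(=O)C(C)(C)C1=O)C(C)C
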